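**Retrosynthetic overview**

1. The target is reached by O-methylation of the 5-allyl-5-hydroxy dienone, which comes from allyl addition to the C5 carbonyl of the 2-aryl-3-methyl-2,3-dihydrobenzofuran-5,6-dione, itself made by ortho-oxygenation of the corresponding 5-phenol.
2. The 5-phenol is disconnected at O1–C7a and C3–C3a: a one-flask [3+2] radical–polar annulation of (R)-1-(3,4-dimethoxyphenyl)prop-2-en-1-ol with p-benzoquinone dimethyl monoketal (hydrogen-atom-transfer Giese addition, ketal exchange, aromatisation).
3. Enabling feature: the dihydrofuran ring (ring B) shares the C3a–C7a edge with the six-membered ring A; C7a carries O1 and C3a lies β to C5, which is para to C7a. Ring A therefore maps onto a quinone monoketal (C5 carbonyl, C7a ketal), and O1–C2(Ar)–C3(CH3) maps onto an aryl vinyl carbinol whose =CH2 becomes the C3 methyl.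
4. The carbinol comes from vinyl Grignard addition to veratraldehyde and Sharpless kinetic resolution. C2 is fixed by the resolution, C3 by 1,2-induction in the key step, and C5 by the late allylation.
5. Ring order: ring A is bought as the dienone, ring B closes in the key step while ring A aromatises, and ring A is then re-dearomatised to the dienone.

Key step: step 3

Remark: benzofuran numbering (O1, C2, C3, C3a, C4–C7, C7a) is used; the target is read as (2R,3R,5S), with aryl and methyl trans and the allyl group on the face of the aryl group.

**Route**

Step 1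
Reactants: 1 3,4-dimethoxybenzaldehyde (veratraldehyde); 2 vinylmagnesium bromide
Product: 3 rac-1-(3,4-dimethoxyphenyl)prop-2-en-1-ol
Conditions: THF, 0 °C; sat. aq NH4Cl
Reagents that add atoms: none
Why: Grignard 1,2-addition to an aromatic aldehyde should give the racemic aryl vinyl carbinol; no stereocontrol is sought here.

Step 2
Reactants: 3 rac-1-(3,4-dimethoxyphenyl)prop-2-en-1-ol
Product: 4 (1R)-1-(3,4-dimethoxyphenyl)prop-2-en-1-ol
Conditions: Ti(OiPr)4 (20 mol %), D-(−)-DIPT (24 mol %), t-BuOOH (0.6 equiv), 4 Å MS, CH2Cl2, −20 °C; stopped past half conversion; chromatography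
Reagents that add atoms: none
Why: Sharpless kinetic resolution: with D-(−)-diisopropyl tartrate the (S)-carbinol should be epoxidised faster (to the erythro epoxy alcohol), so the unreacted (R)-carbinol is recovered, and this fixes C2 of the target.

Step 3
Reactants: 4 (1R)-1-(3,4-dimethoxyphenyl)prop-2-en-1-ol; 5 4,4-dimethoxycyclohexa-2,5-dien-1-one
Product: 8 (2R,3R)-2-(3,4-dimethoxyphenyl)-3-methyl-2,3-dihydro-1-benzofuran-5-ol, via radical conjugate adduct 6 (not isolated), via bicyclic methoxy ketal 7 (not isolated)
Conditions: Fe(acac)3 (30 mol %), PhSiH3, 5 (3 equiv), EtOH/(CH2OH)2, 60 °C; then CSA, rt, same flask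
Reagents that add atoms: none
Why: Proposed new method: an iron hydride formed from Fe(acac)3 and PhSiH3 transfers a hydrogen atom to the terminal CH2 of 4 (which becomes the C3 methyl), the secondary C3 radical adds to a β-carbon of the symmetric dienone 5 (Giese addition, C3–C3a) and the α-keto radical is reduced and protonated to 6; acid then ionises the allylic ketal, the C2 hydroxyl captures the oxocarbenium ion at C7a (O1–C7a, 7), and loss of the second methanol followed by enolisation aromatises ring A. The closest known reaction types are the iron-catalysed reductive olefin–enone coupling by metal-hydride hydrogen-atom transfer and the acid-induced aromatisation of Michael adducts of quinone monoketals; joining them into a [3+2] annulation of an allylic alcohol is the unproven part. The dihydrofuran ring closes by 5-exo-trig attack of O1 on the C7a oxocarbenium carbon, a step made easy because hydroxyl and ketal sit 1,4 to each other after the radical addition. C2 is carried over unchanged from 4, and C3 is set in the radical addition by Felkin–Anh-type 1,2-induction (acceptor anti to the aryl group, the radical methyl next to the carbinol hydrogen), which leads to the 2,3-trans (2R,3R) isomer, while the C3a centre of 6 is erased on aromatisation. The step needs Markovnikov hydrogen-atom transfer, which the monosubstituted alkene secures, radical capture faster than 1,2-aryl shift or over-reduction, which the excess of the doubly activated acceptor 5 secures, and retention of O1 rather than methoxy on C7a, which the five-membered tether secures.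

Step 4
Reactants: 8 (2R,3R)-2-(3,4-dimethoxyphenyl)-3-methyl-2,3-dihydro-1-benzofuran-5-ol
Product: 9 (2R,3R)-2-(3,4-dimethoxyphenyl)-3-methyl-2,3-dihydro-1-benzofuran-5,6-dione
Conditions: IBX (1.1 equiv), DMF, rt; short neutral work-up, used at once
Reagents that add atoms: IBX (2-iodoxybenzoic acid), O=C1OI(=O)(O)c2ccccc12
Why: IBX ortho-oxygenation of an electron-rich phenol to the ortho-quinone: the para position (C7a) is blocked by O1 and oxygen should go to the less hindered ortho carbon C6 (C4 is flanked by the substituted C3a), giving a 4-alkoxy-5-alkyl ortho-quinone stabilised as a vinylogous ester; C2 and C3 are not touched.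

Step 5
Reactants: 9 (2R,3R)-2-(3,4-dimethoxyphenyl)-3-methyl-2,3-dihydro-1-benzofuran-5,6-dione; 10 allyl bromide
Product: 11 (2R,3R,5S)-2-(3,4-dimethoxyphenyl)-5-hydroxy-3-methyl-5-(prop-2-en-1-yl)-3,5-dihydro-1-benzofuran-6(2H)-one
Conditions: In, 10, DMF, rt (preformed allylindium sesquibromide); then 9, −20 °C to 0 °C; aq NH4Cl; chromatography
Reagents that add atoms: none
Why: Barbier-type allylindium 1,2-addition to a 1,2-dione should occur at C5, because the C6 carbonyl is deactivated as a vinylogous ester (O1–C7a=C7–C6=O); the new C5 centre arises by addition to the Re face of C5 (the face of the C2 aryl group, anti to the C3 methyl), a bias expected to be weak, so the C5 epimers, being diastereomers, are to be separated by chromatography.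

Step 6
Reactants: 11 (2R,3R,5S)-2-(3,4-dimethoxyphenyl)-5-hydroxy-3-methyl-5-(prop-2-en-1-yl)-3,5-dihydro-1-benzofuran-6(2H)-one
Product: 12 (2R,3R,5S)-2-(3,4-dimethoxyphenyl)-5-methoxy-3-methyl-5-(prop-2-en-1-yl)-3,5-dihydro-1-benzofuran-6(2H)-one
Conditions: MeI, Ag2O, 4 Å MS, CH2Cl2, rt, dark
Reagents that add atoms: methyl iodide, CI
Why: Silver-oxide-promoted Williamson (Purdie) O-methylation of the tertiary α-hydroxy ketone under non-basic conditions, chosen so that no free alkoxide can start an anionic oxy-Cope or α-ketol shift; C5 keeps its configuration because only the O–H bond reacts.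

**Compound list**

1 | 3,4-dimethoxybenzaldehyde (veratraldehyde) | COc1ccc(C=O)cc1OC | starting material
2 | vinylmagnesium bromide | C=C[Mg]Br | starting material
3 | rac-1-(3,4-dimethoxyphenyl)prop-2-en-1-ol | C=CC(O)c1ccc(OC)c(OC)c1 | intermediate
4 | (1R)-1-(3,4-dimethoxyphenyl)prop-2-en-1-ol | C=C[C@@H](O)c1ccc(OC)c(OC)c1 | intermediate
5 | 4,4-dimethoxycyclohexa-2,5-dien-1-one (p-benzoquinone dimethyl monoketal) | COC1(OC)C=CC(=O)C=C1 | starting material
6 | 5-[(1R,2R)-1-(3,4-dimethoxyphenyl)-1-hydroxypropan-2-yl]-4,4-dimethoxycyclohex-2-en-1-one (either configuration at ring C5) | COC1(OC)C=CC(=O)CC1[C@@H](C)[C@@H](O)c1ccc(OC)c(OC)c1 | intermediate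
7 | (2R,3R)-2-(3,4-dimethoxyphenyl)-7a-methoxy-3-methyl-2,3,3a,4-tetrahydro-1-benzofuran-5(7aH)-one (cis-fused, either ring-fusion configuration) | O1[C@@H](c3ccc(OC)c(OC)c3)[C@H](C)C2CC(=O)C=CC12OC | intermediate
8 | (2R,3R)-2-(3,4-dimethoxyphenyl)-3-methyl-2,3-dihydro-1-benzofuran-5-ol | Oc1cc2c(cc1)O[C@@H](c1ccc(OC)c(OC)c1)[C@@H]2C | intermediate
9 | (2R,3R)-2-(3,4-dimethoxyphenyl)-3-methyl-2,3-dihydro-1-benzofuran-5,6-dione | O=C1C=C2C(=CC1=O)O[C@@H](c1ccc(OC)c(OC)c1)[C@@H]2C | intermediate
10 | allyl bromide (3-bromoprop-1-ene) | C=CCBr | starting material
11 | (2R,3R,5S)-2-(3,4-dimethoxyphenyl)-5-hydroxy-3-methyl-5-(prop-2-en-1-yl)-3,5-dihydro-1-benzofuran-6(2H)-one | C=CC[C@]1(O)C=C2C(=CC1=O)O[C@@H](c1ccc(OC)c(OC)c1)[C@@H]2C | intermediate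
12 | (2R,3R,5S)-2-(3,4-dimethoxyphenyl)-5-methoxy-3-methyl-5-(prop-2-en-1-yl)-3,5-dihydro-1-benzofuran-6(2H)-one | C=CC[C@]1(OC)C=C2C(=CC1=O)O[C@@H](c1ccc(OC)c(OC)c1)[C@@H]2C | target

**Step count and risks**

Total step count: 6. Longest linear sequence: 6 steps (1 → 3 → 4 → 8 → 9 → 11 → 12).

Steps most likely to fail:

Step 3 (Proposed new method). The C3 radical may be diverted before it is trapped (1,2-aryl shift to the carbinyl position, simple reduction, or isomerisation of the allylic alcohol to the ketone). Its addition to 5 may show poor facial selectivity at C3. The oxocarbenium ion may lose a proton while methoxy or ethoxy, not O1, is still on C7a. Acid that is too strong would epimerise C2 of the minor cis isomer and so erode enantiopurity. The fallback uses known chemistry and forms the O1–C7a tether first, so that C3–C3a closes in a ring. It sets out from 4: oxidative dearomatisation of commercial 4-methoxyphenol with PhI(OAc)2 in CH2Cl2 in the presence of 4 (used in excess and recovered) should give the mixed quinone monoketal 4-{[(1R)-1-(3,4-dimethoxyphenyl)prop-2-en-1-yl]oxy}-4-methoxycyclohexa-2,5-dien-1-one F1. Fe(acac)3/PhSiH3 in EtOH then generates the same C3 radical, which should cyclise 5-exo-trig onto the dienone β-carbon with the methyl trans to the aryl group to give 7. CSA aromatises 7, and the fallback comes back to the route at 8.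

Step 5. Face selection at C5 depends on a remote methyl group and may be close to unselective, so that half of the material ends as the C5 epimer; indium metal may also reduce the quinone to the catechol. The fallback gives up substrate control for reagent control. It sets out from 9, which is bound through both carbonyl oxygens to a chiral Lewis acid (Cu(OTf)2 with a tert-butyl bis(oxazoline) ligand, CH2Cl2, −78 °C) and treated with allyltributylstannane. Both ligand antipodes are available, and the one that leaves the Re face of C5 open is used. It comes back to the route at 11 and makes no new compound (F0).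

Step 4. The ortho-quinone may isomerise by proton shift from C3 (quinone methide, then the aromatic benzofuran-5,6-diol), which would erase C2 and C3, and oxygen may be delivered to C4 instead of C6. The fallback separates the oxygenation from the quinone stage and does not isolate 9. It sets out from 8: IBX oxidation followed at once by reductive work-up with aqueous Na2S2O4 should give the storable catechol (2R,3R)-2-(3,4-dimethoxyphenyl)-3-methyl-2,3-dihydro-1-benzofuran-5,6-diol F2, whose regiochemistry can be checked. F2 is then oxidised with Ag2O in CH2Cl2 at 0 °C in the presence of allylboronic acid pinacol ester, so that the quinone is intercepted as it forms, and the fallback comes back to the route at 11.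

**Further compounds**

F1 | step 3 | 4-{[(1R)-1-(3,4-dimethoxyphenyl)prop-2-en-1-yl]oxy}-4-methoxycyclohexa-2,5-dien-1-one | COC1(O[C@H](C=C)c2ccc(OC)c(OC)c2)C=CC(=O)C=C1
F0 | step 5 | none | none
F2 | step 4 | (2R,3R)-2-(3,4-dimethoxyphenyl)-3-methyl-2,3-dihydro-1-benzofuran-5,6-diol | Oc1cc2c(cc1O)O[C@@H](c1ccc(OC)c(OC)c1)[C@@H]2C
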